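The pitfall in Friday's run is to reckon from the starting material because its charge, 600 mM, is larger than the partner's 150 mM. The partner is the limiting reagent, and each target formed takes one partner.

| flask | starting material | partner | catalyst | time |
|---|---|---|---|---|
| Tuesday's | 300 mM | 450 mM | 3.00 mM |  |
| Thursday's | 150 mM | 300 mM | 3.00 mM |  |
| Saturday's | 300 mM | 680 mM | 3.00 mM |  |
| Wednesday's | 450 mM | 450 mM | 3.00 mM |  |
| Friday's | 600 mM | 150 mM | 3.00 mM | 97 min |

- Tuesday's run (time / min: [target] / mM): 3.5: 6; 11: 21; 20: 37; 32: 45; 46: 49; 61: 63; 78: 56; 97: 63
- Thursday's run (time / min: [target] / mM): 3.5: 1; 11: 9; 20: 21; 32: 26; 46: 25; 61: 31; 78: 38; 97: 37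
- Saturday's run (time / min: [target] / mM): 3.5: 8; 11: 19; 20: 39; 32: 36; 46: 44; 61: 43; 78: 45; 97: 33
- Wednesday's run (time / min: [target] / mM): 3.5: 13; 11: 27; 20: 46; 32: 62; 46: 82; 61: 86; 78: 93; 97: 109

(scatter of a reading: 4 mM)

- Overall: starting material + partner -> target, with catalyst as catalyst.
- Constant volume, constant temperature.
- The analysis sees a species whether free or bound.
- An order is taken over about fifteen percent of the charge, up and down.

1. the exponent of [starting material] in the starting rate at the charge of the Tuesday's run (at the point where two percent of the starting material have become target) (one fixed amount of target, the same in the runs compared)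
2. the exponent of [partner] in the starting rate at the charge of the Tuesday's run (at the point where two percent of the starting material have become target)
3. target in the Friday's run at 97 min, as a share of the starting material charged

Let x be the share of the starting material charged that has become target. The partner's balance caps x in Friday's run at the ceiling 0.250. Wednesday's run has the lowest ratio of partner to starting material, and its reading at 20 min gives a pace of 0.00511 min⁻¹ in x. Pace times time over ceiling gives 1.98 for Friday's run. This is the fill number: how many times that starting pace would fill the ceiling in the time asked.

If the pace falls in step with the partner remaining, x = ceiling × (1 − exp(−fill number)), which gives 21.6% for Friday's run.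

The test is Wednesday's run itself, whose ceiling is 1.00. The same formula gives 39.1% there, but the reading at 97 min is 24.2%, so one number was not enough. Scaling Friday's figure by that shortfall gives 13.4%, and this reckoning commits to the middle of the two, 17.5%.

The forecast gives orders of 0.7 and 0.1 and a share of 15%, which is lower than the share reckoned here. Its stated ground is: “All runs stall far below full conversion”.

Friday's run gives 18.4%, and the orders are 1.1 and 0.17.

    catalyst + starting material + partner → target + catalyst (26.04 M⁻² min⁻¹)
    catalyst + partner ⇌ idle catalyst-reagent complex, settled at all times (7.610 M⁻¹)
    target + partner → side product (0.06660 M⁻¹ min⁻¹)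

The forecast's share lies within its margin, while both its orders are too low. Tuesday's run holds 450 mM of partner; Saturday's run holds 680 mM, and the starting rate of Saturday's run is 1.0 times that of the other run. Friday's target stands at 73.6% of the ceiling, which in the balance means a fill number of 1.33 rather than 1.98. The pace behind that number puts a quarter of Wednesday's starting material at 56.3 min, but Wednesday's run gets there later, at 128 min.

All runs were generated by integration for an exercise, and the scatter is random.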